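A unit of reagent cannot serve both the substrate and the single product. That was the opening point of a short meeting on these flasks.

| flask | substrate | reagent | scavenger | time |
|---|---|---|---|---|
| midnight | 0.50 mM | 0.600 mM (fed, over 6.0 s) | 0.750 mM | 12 s |
| spring | 0.50 mM | 0.600 mM (fed, over 6.0 s) | 1.50 mM | 12 s |
| winter | 0.50 mM | 0.600 mM (fed, over 6.0 s) | 3.00 mM | 12 s |

    scavenger + released group → scavenged by-product (k1 = 23000 M⁻¹ s⁻¹)
    reagent + single product → bis adduct + released group (k2 = 53 M⁻¹ s⁻¹)
    substrate + reagent → single product + released group (k3 = 690 M⁻¹ s⁻¹)
    substrate + released group ⇌ idle adduct, settled at all times (K4 = 4600 M⁻¹)

- released group is meant together with its idle adduct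
- run time (midnight): 12 s

- part of the substrate that has reacted at the end, midnight
- part of the substrate that has reacted at the end, spring
- part of the substrate that has reacted at the end, winter
- what raising the concentration of scavenger from its lowest to its highest value here does to the part of the substrate that has reacted (changes below 5 percentage points count as none) (it falls / no change / it rises)

Item one was the scavenger. I argued it would not matter. In midnight its charge of 0.750 mM is more than the 0.600 mM of reagent, and each reagent used releases one group. Scavenger at its midnight charge removes free released group with a half-life of 0.040 s, much shorter than the 1.7 s of substrate by its own step with the whole reagent charge counted as present at once. So I set the idle adduct aside.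

Item two was the substrate. I proposed two passes. Reagent fed steadily has on average been in the flask for 9.00 s at the end, so I used that time in a plain second-order law. With the full charge, the first pass gave 83.8%. I then put that answer back. The selectivity factor, the bis constant over the single constant, is 0.0768. The usual split of consecutive steps then gave bis adduct at 7.15% of the substrate charged. That left 0.564 mM of working reagent, the charge less what the bis step takes. The second pass gave 81.2%. I entered that figure for midnight, the same for spring and winter, and no change.

The forecaster reported 81% for midnight, 81.2% for spring and 81.3% for winter, with the trend as no change. The stated ground was that the problem “reduces to feed plus second-order kinetics”, stepped by hand.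

Midnight gave 81.4%, spring 81.5% and winter 81.5%, a change of 0.094 percentage points, so no change.

The rate to watch is the split of reagent: at 12.0 s in midnight, substrate was using it 3.2 times as fast as single product was. Bis adduct in midnight then stood at 6.41% of the substrate charged, which puts the working reagent of midnight at 0.568 mM. For the neighbour of midnight with 1.0 mM of reagent, the first pass gives 97.7%. Its working reagent comes to 0.904 mM, and the second pass gives 96.2%. That neighbour flask gave 96.5%.

The numbers stand for no real mixture; what happens was integrated by code.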